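**Zero start.** A racemate starts with no excess, so any lead of right-handed substrate in these runs grew after the charge.

| flask | left-handed substrate | right-handed substrate | reagent | catalyst | added ligand | remark | time |
|---|---|---|---|---|---|---|---|
| dusk | 0.16 M | 0.16 M | 3 equiv | 0.27 mol% | 0.50 mM | the very flask that is asked about, followed so far |  |
| winter | 0.16 M | 0.16 M | 3 equiv | 0.18 mol% | 0.50 mM | run made earlier |  |
| flask | 0.16 M | 0.16 M | 3.00 equiv | 0.27 mol% | 0.50 mM |  | 2.5 h |

dusk run (percent of the left-handed substrate and right-handed substrate together charged)

| time / min | left-handed substrate / % | right-handed substrate / % |
|---|---|---|
| 20.0 | 27.6 | 33.2 |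
| 40.0 | 18.3 | 22.8 |
| 60.0 | 12.5 | 15.3 |
| 80.0 | 10.9 | 11.4 |

winter run (percent of the left-handed substrate and right-handed substrate together charged)

| time / h | left-handed substrate / % | right-handed substrate / % |
|---|---|---|
| 0.200 | 39.6 | 42.2 |
| 0.500 | 27.2 | 34.2 |
| 1.00 | 19.9 | 22.7 |
| 2.50 | 9.2 | 7.9 |

(each reading ± 1 percentage point)

- catalyst is single-handed; left-handed substrate and right-handed substrate are mirror images of each other, charged as a racemate, each of them at the stated concentration
- the analysis behind the earlier runs scatters by 1 percentage point, standard deviation
- an excess is the difference of the two amounts in percent of their sum
- an excess is below zero if the other one leads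

1. part of the left-handed substrate and right-handed substrate charged together that has reacted at 2.5 h
2. excess of left-handed product over right-handed product in the product at 2.5 h
3. excess of right-handed substrate over left-handed substrate among what is left of the two at 2.5 h

**Two runs.** Dusk, the flask itself followed to 80.0 min, and winter differ in catalyst loading, 0.27 mol% against 0.18 mol%. I sum each run's gaps, right-handed minus left-handed substrate, and divide by the summed amounts of both. This gives 8.82% for dusk and 5.47% for winter. I call it the steady excess, the lead of right-handed substrate that a run holds while both substrates fall.

The two stand in the ratio 1.61, and the loadings in 1.50. In dusk, right-handed over left-handed substrate reads 1.20 at 20.0 min and 1.22 at 60.0 min, not widening as a plain kinetic resolution would. So I read a dynamic kinetic resolution: the catalyst favours left-handed substrate, an exchange between the mirror images pulls the gap back, and more catalyst holds a wider gap. Winter's last gap, 1.3 percentage points the other way, sits near the scatter of 1 point.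

**My reckoning.** The flask is dusk continued to 2.5 h, so I expect an excess of right-handed substrate near 8.82%, and left-handed product ahead.

**The result.** The forecast gives 91.6% reacted, an excess of left-handed product of −2.6% and an excess of right-handed substrate of −29%, saying “The excess inverts”. The flask gives 91.1% reacted, an excess of left-handed product of 20.3% and an excess of right-handed substrate of 7.10%.

    reagent + catalyst + left-handed substrate → catalyst + left-handed product (k = 280 /M²/min)
    reagent + catalyst + right-handed substrate → catalyst + right-handed product (k = 160 /M²/min)
    catalyst + added ligand ⇌ idle complex, settled at all times (K = 1400 /M)
    left-handed substrate ⇌ right-handed substrate (k = 0.0240 /min)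

**The neighbour.** The flask's excess of right-handed substrate, 7.10%, stands beside my 8.82%. A neighbour charged with 0.0020 M of added ligand keeps 29.6% of its catalyst free, the rest sitting as idle complex, against 66.7% in the flask. Scaling the steady excess by working catalyst gives 3.91%. That neighbour ends with an excess of right-handed substrate of 4.11%.

(The runs come from a simulation on assumed constants, noise included.)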